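## Structural features

The target is a daucane diester. A cyclopentane (ring A, C1–C5) is trans-fused through the C1–C5 bond to a cycloheptene (ring B: C1, C5, C6, C7, C8, C9, C10) whose only alkene, C8=C9, carries the C8 methyl. Daucane numbering is used throughout: C1 is the methyl-bearing fusion carbon, C4 the isopropyl carbinol (C11 its methine), C5 the fusion CH, C6 the 4-hydroxybenzoyloxy carbon and C10 the 3-methylbutanoyloxy carbon. The five stereocentres form one contiguous array, C10–C1–C5(–C6)–C4, with configuration 1S,4S,5S,6R,10R. On ring A the C1 methyl, the C5–C6 bond and the isopropyl group lie on one face and C10, H5 and the C4 hydroxyl on the other; on ring B the C6 oxygen is syn and the C10 oxygen anti to the angular methyl. The fragile groups are the tertiary C4 alcohol (dehydration, and retro-aldol once C6 is a carbonyl), the secondary allylic ester at C10 next to a quaternary carbon, the two different esters (no migration or exchange allowed) and the free phenol. The real difficulty is the quaternary C1 flanked by three stereocentres, together with two hindered secondary carbinols of opposite sense that must be set independently and acylated differently. The key step uses the fact that C1 and C5 are adjacent and each carries one exocyclic carbon at the carboxyl level (C10 and C6) in a trans relationship, while C2–C3 and C4–C11 make up a four-carbon unit. This is the pattern of an (E)-2-methylbutenedioate joined to a butadiene.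

## Logic of the disconnections

31 to 30: the phenol O–Si bond is cut. The aroyl unit can then be introduced as a monofunctional acid, and no free phenol is present during acylation or metathesis. Nothing is simplified in the skeleton. The forward step needs a desilylation that spares two esters, a tertiary alcohol and an allylic ester.

30 to 29: the C8=C9 bond of ring B is cut (metathesis retron). It is the only alkene, it is trisubstituted, and cutting it makes no stereocentre in the ring closure because C6 and C10 are already set and acylated. The bicycle becomes a cyclopentane with two side arms. The forward step must engage a vinyl group next to quaternary C1 and a 1,1-disubstituted alkene.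

29 to 24 and 27 (27 from 25 via 26): the acyl C–O bond at O6 is cut, so the aromatic ester arrives after all hydride and organometallic steps. The forward step must acylate a hindered secondary hydroxyl beside an unprotected tertiary one, via 28.

24 to 23, then 22 and 21: the C6–C7 bond is cut (homoallylic alcohol retron), which removes four carbons and the C6 stereocentre. The forward step needs reagent-controlled face selection on an aldehyde flanked by two fully substituted carbons. 23 comes from 21 by unmasking and oxidising C6.

21 to 20, 19, 18 and 17: at C10 the acyl C–O bond, then the C10–H bond, then the C9–C10 bond are cut. Direct vinyl addition to 17 is predicted by both the Felkin–Anh and the chelate model to favour the wrong epimer. The configuration is therefore set by hydride delivery to 19, where reagent and substrate preferences should agree. 17 comes from 16 by adjusting the oxidation level.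

16 to 15 and 14: the isopropyl group is traced to an acetyl group; the C11=CH2 bond is cut (methylenation retron). This removes no stereocentre but leaves a carbonyl that activates C4.

14 to 12 (via 13): the C4–O bond is cut. Oxygen is delivered to a planar C4 radical or enolate anti to the C5 arm, which removes the C4 stereocentre and gives a simple enone. The forward step must add oxygen on the H5 face and at C4 only.

12 to 11 and 10: the C11–CH3 bond is cut (methyl addition to an enal, then oxidation).

10 to 7 (via 9 and 8): the C3=C4 bond is cut (aldol condensation retron) and C3 is reconnected to C11. The cyclopentene becomes a cyclohexene, which is a Diels–Alder retron. The forward step must enolise toward C4 and not toward C2.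

7 to 6, 4 (via 5) and 3: the two carboxyl carbons are told apart immediately after the cycloaddition. The C6 carboxyl, on the tertiary carbon, is taken down to a protected carbinol. C5 is then no longer α to a carbonyl and cannot epimerise, and the C10 ester stays as the only acyl group. The forward step needs mono-saponification at the less hindered ester.

3 to 1 and 2: the C1–C2 and C4–C5 bonds are cut. One ring, two skeletal bonds and both ring-fusion stereocentres go back to two commercial, achiral compounds. The forward step needs only enantioface selection, since the trans relationship follows from the alkene geometry. Mapped onto C1 and C5 of 31, 3 must be the (1S,2S) enantiomer with trans esters.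

## Other disconnections considered

Alternative 1: The cut is at C1–C10 and C5–C6. In the forward key step a chiral copper catalyst adds the α-silylvinyl alane A4 to 3-methylcyclopent-2-enone A2, creating quaternary C1. The aluminium enolate then adds at C5 to the aldehyde A3, trans to the new alkenyl group, giving the cyclopentanone A1.
- In its favour: two skeletal bonds and both fusion centres form in one flask on a purchased five-membered ring, with no ring contraction. In bond economy for ring A this is better than the chosen plan. In catalyst control of absolute configuration it is equal.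
- Against it here:
  - C4 arrives as a ketone. An isopropyl nucleophile would approach anti to the C5 arm and place the isopropyl group on the wrong face, whereas the chosen route brings in oxygen, which is needed on exactly that face.
  - The C6 carbinol of A1 is the wrong epimer and must be inverted at a hindered centre.
  - A1 is a β-hydroxy ketone, open to retro-aldol and dehydration.
  - Quaternary-centre formation by alkenyl addition is less secure on five-membered enones than on six-membered ones.
  - Ring B is still open, and C10 carries silicon and not oxygen, so the C10 oxygen and its configuration remain to be added next to the quaternary carbon.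
- Comparison: structurally the alternative maps C1, C5 and C6 directly but works against C4. Mechanistically it depends on enolate trapping selectivity, where the cycloaddition fixes the trans relationship by alkene geometry. In step count it is shorter at the front and longer at the back.

Alternative 2: The cut is at C1–C5 and C1–C10, both bonds to one carbene carbon. In the forward key step Rh2(OAc)4 decomposes the diazoketone A6. The carbenoid adds across the ipso–ortho bond of the electron-rich arene, and 6π-electrocyclic opening of the norcaradiene gives the bicyclic trienone A5.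
- In its favour: every ring carbon, the C8 methyl and oxygen at C6 and C10 are in place after one step, and ring B needs no separate closure. In skeletal step economy this is better than the chosen plan.
- Against it here:
  - The carbenoid carries a methyl group, so a 1,2-hydride shift to an enone competes.
  - C1 must be controlled from C4 through a flexible tether.
  - In A5 the carbons C5, C6 and C10 are all sp2. The trans ring fusion and both carbinol configurations would have to come from reductions of a bis-enol ether triene in which only C8=C9 may survive, and the C2 carbonyl must be removed.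
  - The benzylic tertiary carbinol of A6 needs its own asymmetric synthesis.
- Comparison: the structural mapping of the arene onto ring B is excellent. Mechanistically, carbenoid chemoselectivity is harder to predict than a concerted cycloaddition. The front end is shorter but the back end carries three unsolved stereocentres, against two set at once in the chosen route. Both plans are equal in needing separate solutions for C6 and C10.

Alternative 3: The cut is at C8–C9 and C9–C10 (insertion of C9). In the forward key step the silyl enol ether A8 of a trans-hydrindanone is cyclopropanated by CH2I2/Et2Zn (Simmons–Smith). FeCl3 then opens the siloxycyclopropane and HCl is eliminated, giving the cycloheptenone A7.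
- In its favour: absolute configuration would come from the chiral pool, and the ring expansion is a robust, well-understood reaction. In certainty of the key step it is equal or better. A8 can enolise only toward C8 because C1 is quaternary, which is better than the regiochemical question in step 5 of the chosen route. A7 is formally only a reduction, an acylation and a desilylation from 31.
- Against it here:
  - Hydride should attack the C10 carbonyl of A7 anti to the angular methyl and give the alcohol syn to it, the epimer of 31. That calls for reagent override or inversion at a neopentyl allylic centre.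
  - Building A8 from a monoterpene, with quaternary C1, the C4 carbinol, the trans fusion and the C6 ester, is long.
  - FeCl3 must be tolerated by a tertiary alcohol and an aryl silyl ether.
- Comparison: structurally the key step comes late, on a valuable intermediate. The overall count is likely higher than in the chosen plan, which sets C10 on an open chain.

Key step: step 1

Assumption: the sense of induction in the reagent-controlled steps 14 and 18 is assigned from the standard transition-state models; each chiral reagent is available as both antipodes, so an inverted sense would be met by the antipodal reagent with no other change. The catalyst of step 1 is also available as both antipodes, and the one that leads to 3 is assigned by a test reaction.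

## Route

Step 1
Reactants: 1 buta-1,3-diene; 2 dimethyl mesaconate [dimethyl (2E)-2-methylbut-2-enedioate]
Product: 3 dimethyl (1S,2S)-1-methylcyclohex-4-ene-1,2-dicarboxylate
Conditions: 3,3-diphenyl-1-(2-methylphenyl)tetrahydropyrrolo[1,2-c][1,3,2]oxazaborolium bis(trifluoromethanesulfonyl)imide, 20 mol% [whichever enantiomer leads to (1S,2S)-3; from α,α-diphenylprolinol, tri(o-tolyl)boroxine, HNTf2]; 1 (10 equiv), CH2Cl2, −20 to 23 °C, sealed vessel
Reagents that add atoms: none
Why: This is a Lewis-acid-accelerated Diels–Alder reaction in which boron binds the carbonyl of the ester on the C–H carbon of 2, the only one with an α-C–H for the secondary C–H···O contact to the ring oxygen, lowering the LUMO and holding the enoate over one aryl group. The closest known reaction type is the oxazaborolidinium-catalysed cycloaddition of butadiene with fumarate, acrylate and trisubstituted ester dienophiles. The cyclohexene closes in one concerted, asynchronous, suprafacial–suprafacial [4π+2π] event that forms C1–C2 and C5–C4 together; it is an intermolecular annulation, and with an unsubstituted symmetric diene neither regiochemistry nor endo/exo topology affects the product. The trans relationship of the C10 and C6 carboxyls, and so of the C1 methyl and H5, is copied stereospecifically from the (E)-alkene. The absolute configuration (1S,2S) depends on which enantioface the shielded complex leaves open, that is, on the catalyst antipode. The step therefore needs only enantioface selection, which single-point binding at the less hindered α-H ester plus aryl shielding should secure. The second ester supplies the reactivity that a β,β-disubstituted enoate would otherwise lack toward butadiene.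

Step 2
Reactants: 3 dimethyl (1S,2S)-1-methylcyclohex-4-ene-1,2-dicarboxylate
Product: 4 (1S,6S)-6-(methoxycarbonyl)-6-methylcyclohex-3-ene-1-carboxylic acid
Conditions: LiOH·H2O (1.05 equiv), THF/MeOH/H2O, 0 to 23 °C; then 1 M HCl
Reagents that add atoms: lithium hydroxide, [Li+].[OH-]
Why: Saponification is much faster at the ester on the tertiary ring carbon than at the neopentyl-type ester on quaternary C1, so one equivalent of hydroxide should give the C6 acid. The carboxylate that forms protects C5 from epimerisation.

Step 3
Reactants: 4 (1S,6S)-6-(methoxycarbonyl)-6-methylcyclohex-3-ene-1-carboxylic acid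
Product: 6 methyl (1S,6S)-6-(hydroxymethyl)-1-methylcyclohex-3-ene-1-carboxylate, via isobutyl carbonate mixed anhydride 5 (not isolated)
Conditions: iBuOCOCl, N-methylmorpholine, THF, −15 °C; then NaBH4, H2O, 0 °C
Reagents that add atoms: none
Why: Mixed-anhydride activation followed by borohydride reduction takes only the activated acyl group to the primary alcohol and leaves the hindered methyl ester and the ring alkene untouched (free borane could hydroborate the alkene). From here C5 is no longer α to a carbonyl and is configurationally secure.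

Step 4
Reactants: 6 methyl (1S,6S)-6-(hydroxymethyl)-1-methylcyclohex-3-ene-1-carboxylate
Product: 7 methyl (1S,6S)-6-{[(tert-butyldimethylsilyl)oxy]methyl}-1-methylcyclohex-3-ene-1-carboxylate
Conditions: tBuMe2SiCl, imidazole, CH2Cl2, 0 to 23 °C
Reagents that add atoms: tert-butyldimethylsilyl chloride, CC(C)(C)[Si](C)(C)Cl
Why: Standard silylation of a primary alcohol. Prompt protection also prevents lactonisation onto the neighbouring ester and lactol formation after the ozonolysis.

Step 5
Reactants: 7 methyl (1S,6S)-6-{[(tert-butyldimethylsilyl)oxy]methyl}-1-methylcyclohex-3-ene-1-carboxylate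
Product: 10 methyl (1S,5S)-5-{[(tert-butyldimethylsilyl)oxy]methyl}-4-formyl-1-methylcyclopent-3-ene-1-carboxylate, via secondary ozonide 8 (not isolated), via dialdehyde 9 (not isolated)
Conditions: O3, CH2Cl2, −78 °C; PPh3, −78 to 23 °C; then Bn2NH·CF3CO2H (0.3 equiv), toluene, 23 to 50 °C
Reagents that add atoms: ozone, [O-][O+]=O
Why: Ozonolysis with reductive work-up cleaves the only alkene to the 1,6-dialdehyde, and amine-catalysed (enamine) intramolecular aldol condensation closes the five-membered ring by 5-(enolexo)-exo-trig attack of C4 on the C3 aldehyde, then dehydrates to the conjugated enal. C4 should be the nucleophile because its enamine sits next to a tertiary carbon, whereas the alternative nucleophile C2 is neopentyl (next to quaternary C1). No stereocentre is formed.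

Step 6
Reactants: 10 methyl (1S,5S)-5-{[(tert-butyldimethylsilyl)oxy]methyl}-4-formyl-1-methylcyclopent-3-ene-1-carboxylate
Product: 11 methyl (1S,5S)-5-{[(tert-butyldimethylsilyl)oxy]methyl}-4-(1-hydroxyethyl)-1-methylcyclopent-3-ene-1-carboxylate (both carbinol epimers)
Conditions: CH3MgBr (1.2 equiv), THF, −78 °C; aq. NH4Cl
Reagents that add atoms: methylmagnesium bromide, C[Mg]Br
Why: 1,2-Addition of a Grignard reagent to the enal at low temperature. The ester on the quaternary carbon is too hindered to compete, and the new carbinol centre is removed in the next step.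

Step 7
Reactants: 11 methyl (1S,5S)-5-{[(tert-butyldimethylsilyl)oxy]methyl}-4-(1-hydroxyethyl)-1-methylcyclopent-3-ene-1-carboxylate
Product: 12 methyl (1S,5S)-4-acetyl-5-{[(tert-butyldimethylsilyl)oxy]methyl}-1-methylcyclopent-3-ene-1-carboxylate
Conditions: Dess–Martin periodinane, NaHCO3, CH2Cl2, 0 to 23 °C
Reagents that add atoms: none
Why: Dess–Martin oxidation of a secondary allylic alcohol under buffered conditions gives the enone.

Step 8
Reactants: 12 methyl (1S,5S)-4-acetyl-5-{[(tert-butyldimethylsilyl)oxy]methyl}-1-methylcyclopent-3-ene-1-carboxylate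
Product: 14 methyl (1S,2S,3R)-3-acetyl-2-{[(tert-butyldimethylsilyl)oxy]methyl}-3-hydroxy-1-methylcyclopentane-1-carboxylate, via tertiary hydroperoxide 13 (not isolated)
Conditions: Mn(dpm)3 [tris(2,2,6,6-tetramethylheptane-3,5-dionato)manganese] (10 mol%), PhSiH3 (2 equiv), O2 (1 atm), iPrOH/CH2Cl2, 0 °C; then P(OEt)3
Reagents that add atoms: dioxygen, O=O
Why: This is a Mukaiyama-type hydration–oxidation of an enone: a metal hydride transfers a hydrogen atom to the β-carbon C3, O2 captures the C4 radical or manganese enolate, and phosphite reduces the hydroperoxide; the reaction type is known for 1-acylcycloalkenes. Oxygen should enter anti to the adjacent C5 arm and the C1 methyl, on the H5 face, which gives the C4 hydroxyl of the target. No enolate is made by deprotonation, so the regiochemistry is unambiguous.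

Step 9
Reactants: 14 methyl (1S,2S,3R)-3-acetyl-2-{[(tert-butyldimethylsilyl)oxy]methyl}-3-hydroxy-1-methylcyclopentane-1-carboxylate
Product: 15 methyl (1S,2S,3R)-2-{[(tert-butyldimethylsilyl)oxy]methyl}-3-hydroxy-1-methyl-3-(prop-1-en-2-yl)cyclopentane-1-carboxylate
Conditions: Ph3PCH3Br (4 equiv), KOtBu (3.8 equiv), THF, 0 to 40 °C
Reagents that add atoms: methyltriphenylphosphonium bromide, [Br-].C[P+](c1ccccc1)(c1ccccc1)c1ccccc1
Why: Wittig methylenation of the methyl ketone with excess ylide, which tolerates the free tertiary hydroxyl as its alkoxide. The ester on the quaternary carbon is inert to the ylide.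

Step 10
Reactants: 15 methyl (1S,2S,3R)-2-{[(tert-butyldimethylsilyl)oxy]methyl}-3-hydroxy-1-methyl-3-(prop-1-en-2-yl)cyclopentane-1-carboxylate
Product: 16 methyl (1S,2S,3S)-2-{[(tert-butyldimethylsilyl)oxy]methyl}-3-hydroxy-1-methyl-3-(propan-2-yl)cyclopentane-1-carboxylate
Conditions: H2 (1 atm), Pd/C, EtOAc, 23 °C
Reagents that add atoms: none
Why: Heterogeneous hydrogenation of the 1,1-disubstituted alkene gives the isopropyl group. No stereocentre is created because C11 ends with two methyl groups.

Step 11
Reactants: 16 methyl (1S,2S,3S)-2-{[(tert-butyldimethylsilyl)oxy]methyl}-3-hydroxy-1-methyl-3-(propan-2-yl)cyclopentane-1-carboxylate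
Product: 17 (1S,2S,3S)-2-{[(tert-butyldimethylsilyl)oxy]methyl}-3-hydroxy-1-methyl-3-(propan-2-yl)cyclopentane-1-carbaldehyde
Conditions: iBu2AlH (3 equiv), CH2Cl2, −78 °C; aq. potassium sodium tartrate
Reagents that add atoms: none
Why: Low-temperature iBu2AlH reduction should stop at the aldehyde level because the tetrahedral aluminium hemiacetal of an α-quaternary ester, held further by the cis C4 alkoxide, survives until work-up. The product may rest as its bridged lactol, which behaves as the aldehyde in the next step.

Step 12
Reactants: 17 (1S,2S,3S)-2-{[(tert-butyldimethylsilyl)oxy]methyl}-3-hydroxy-1-methyl-3-(propan-2-yl)cyclopentane-1-carbaldehyde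
Product: 18 1-[(1S,2S,3S)-2-{[(tert-butyldimethylsilyl)oxy]methyl}-3-hydroxy-1-methyl-3-(propan-2-yl)cyclopentyl]prop-2-en-1-ol (both C10 epimers)
Conditions: CH2=CHMgBr (4 equiv), THF, −78 to 0 °C; aq. NH4Cl
Reagents that add atoms: vinylmagnesium bromide, C=C[Mg]Br
Why: Grignard addition to a non-enolisable aldehyde; one equivalent is spent on the tertiary hydroxyl and opens any lactol. Selectivity is not sought here because the carbinol is re-set after oxidation.

Step 13
Reactants: 18 1-[(1S,2S,3S)-2-{[(tert-butyldimethylsilyl)oxy]methyl}-3-hydroxy-1-methyl-3-(propan-2-yl)cyclopentyl]prop-2-en-1-ol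
Product: 19 1-[(1S,2S,3S)-2-{[(tert-butyldimethylsilyl)oxy]methyl}-3-hydroxy-1-methyl-3-(propan-2-yl)cyclopentyl]prop-2-en-1-one
Conditions: Dess–Martin periodinane, NaHCO3, CH2Cl2, 0 °C
Reagents that add atoms: none
Why: Dess–Martin oxidation of the secondary allylic alcohol; the tertiary alcohol cannot be oxidised. The hindered tert-alkyl vinyl ketone is used at once.

Step 14
Reactants: 19 1-[(1S,2S,3S)-2-{[(tert-butyldimethylsilyl)oxy]methyl}-3-hydroxy-1-methyl-3-(propan-2-yl)cyclopentyl]prop-2-en-1-one
Product: 20 (1R)-1-[(1S,2S,3S)-2-{[(tert-butyldimethylsilyl)oxy]methyl}-3-hydroxy-1-methyl-3-(propan-2-yl)cyclopentyl]prop-2-en-1-ol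
Conditions: (S)-2-methyl-CBS-oxazaborolidine (0.5 equiv), catecholborane (2.5 equiv), toluene, −78 °C; MeOH, then aq. NaOH wash
Reagents that add atoms: none
Why: CBS reduction with catecholborane is 1,2-selective for enones; with quaternary C1 as the large and the vinyl group as the small substituent, the (S)-catalyst should give the (R)-carbinol. Felkin–Anh attack anti to the C5 branch leads to the same alcohol, so reagent and substrate preferences should reinforce each other.

Step 15
Reactants: 20 (1R)-1-[(1S,2S,3S)-2-{[(tert-butyldimethylsilyl)oxy]methyl}-3-hydroxy-1-methyl-3-(propan-2-yl)cyclopentyl]prop-2-en-1-ol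
Product: 21 (1R)-1-[(1S,2S,3S)-2-{[(tert-butyldimethylsilyl)oxy]methyl}-3-hydroxy-1-methyl-3-(propan-2-yl)cyclopentyl]prop-2-en-1-yl 3-methylbutanoate
Conditions: (CH3)2CHCH2COCl (2 equiv), pyridine, DMAP (0.2 equiv), CH2Cl2, 0 to 23 °C
Reagents that add atoms: 3-methylbutanoyl chloride, CC(C)CC(=O)Cl
Why: DMAP-catalysed acylation of the secondary allylic alcohol. The tertiary C4 hydroxyl, flanked by the isopropyl group, is too hindered to react.

Step 16
Reactants: 21 (1R)-1-[(1S,2S,3S)-2-{[(tert-butyldimethylsilyl)oxy]methyl}-3-hydroxy-1-methyl-3-(propan-2-yl)cyclopentyl]prop-2-en-1-yl 3-methylbutanoate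
Product: 22 (1R)-1-[(1S,2S,3S)-3-hydroxy-2-(hydroxymethyl)-1-methyl-3-(propan-2-yl)cyclopentyl]prop-2-en-1-yl 3-methylbutanoate
Conditions: HF·pyridine, pyridine, THF, 0 to 23 °C
Reagents that add atoms: none
Why: Fluoride cleavage of the primary silyl ether under buffered, weakly acidic conditions that should not cause acyl migration or ionisation of the allylic ester.

Step 17
Reactants: 22 (1R)-1-[(1S,2S,3S)-3-hydroxy-2-(hydroxymethyl)-1-methyl-3-(propan-2-yl)cyclopentyl]prop-2-en-1-yl 3-methylbutanoate
Product: 23 (1R)-1-[(1S,2R,3S)-2-formyl-3-hydroxy-1-methyl-3-(propan-2-yl)cyclopentyl]prop-2-en-1-yl 3-methylbutanoate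
Conditions: Dess–Martin periodinane, NaHCO3, CH2Cl2, 0 to 23 °C
Reagents that add atoms: none
Why: Buffered Dess–Martin oxidation gives the β-hydroxy aldehyde without base, so neither epimerisation at C5 nor loss of the C4 hydroxyl is triggered. The descriptor at C5 changes only through CIP priorities, and the aldehyde is used without storage.

Step 18
Reactants: 23 (1R)-1-[(1S,2R,3S)-2-formyl-3-hydroxy-1-methyl-3-(propan-2-yl)cyclopentyl]prop-2-en-1-yl 3-methylbutanoate
Product: 24 (1R)-1-[(1S,2S,3S)-3-hydroxy-2-[(1R)-1-hydroxy-3-methylbut-3-en-1-yl]-1-methyl-3-(propan-2-yl)cyclopentyl]prop-2-en-1-yl 3-methylbutanoate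
Conditions: (+)-Ipc2B(CH2C(CH3)=CH2) [from (+)-Ipc2BOMe and CH2=C(CH3)CH2MgCl, Et2O, −78 to 23 °C], then 23, Et2O, −78 °C; NaBO3·4H2O, THF/H2O, 23 °C
Reagents that add atoms: (+)-B-(2-methylallyl)diisopinocampheylborane, C=C(C)CB([C@H]1C[C@H]2C[C@@H]([C@@H]1C)C2(C)C)[C@H]1C[C@H]2C[C@@H]([C@@H]1C)C2(C)C; its methallyl source 2-methylallylmagnesium chloride, C=C(C)C[Mg]Cl
Why: Allylboration runs through a closed six-membered chair transition state. The aldehyde is flanked by two fully substituted carbons and has no useful intrinsic bias, so C6 is set by the (−)-α-pinene-derived reagent, which should add to the Re face and give the (R)-carbinol. The borane does not touch the ester or the terminal alkene, and perborate work-up is mild enough for the allylic ester.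

Step 19
Reactants: 25 4-hydroxybenzoic acid
Product: 27 4-[(tert-butyldimethylsilyl)oxy]benzoic acid, via bis-silylated benzoate 26 (not isolated)
Conditions: tBuMe2SiCl (2.4 equiv), imidazole, DMF, 23 °C; then AcOH/THF/H2O, 23 °C
Reagents that add atoms: tert-butyldimethylsilyl chloride, CC(C)(C)[Si](C)(C)Cl
Why: Exhaustive silylation followed by selective hydrolysis of the labile silyl ester leaves the phenol protected and the acid free.

Step 20
Reactants: 24 (1R)-1-[(1S,2S,3S)-3-hydroxy-2-[(1R)-1-hydroxy-3-methylbut-3-en-1-yl]-1-methyl-3-(propan-2-yl)cyclopentyl]prop-2-en-1-yl 3-methylbutanoate; 27 4-[(tert-butyldimethylsilyl)oxy]benzoic acid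
Product: 29 (1R)-1-[(1S,2S,5S)-2-hydroxy-5-methyl-5-{(1R)-1-[(3-methylbutanoyl)oxy]prop-2-en-1-yl}-2-(propan-2-yl)cyclopentyl]-3-methylbut-3-en-1-yl 4-[(tert-butyldimethylsilyl)oxy]benzoate, via trichlorobenzoyl mixed anhydride 28 (not isolated)
Conditions: 2,4,6-Cl3C6H2COCl, Et3N, THF, 23 °C; then 24, DMAP, toluene, 23 to 50 °C
Reagents that add atoms: none
Why: In this Yamaguchi esterification DMAP attacks the unhindered aroyl carbonyl of the mixed anhydride, and the acylpyridinium acylates the hindered secondary C6 hydroxyl. The tertiary hydroxyl does not react.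

Step 21
Reactants: 29 (1R)-1-[(1S,2S,5S)-2-hydroxy-5-methyl-5-{(1R)-1-[(3-methylbutanoyl)oxy]prop-2-en-1-yl}-2-(propan-2-yl)cyclopentyl]-3-methylbut-3-en-1-yl 4-[(tert-butyldimethylsilyl)oxy]benzoate
Product: 30 (3S,3aS,4R,8R,8aS)-3-hydroxy-6,8a-dimethyl-8-[(3-methylbutanoyl)oxy]-3-(propan-2-yl)-1,2,3,3a,4,5,8,8a-octahydroazulen-4-yl 4-[(tert-butyldimethylsilyl)oxy]benzoate
Conditions: second-generation Grubbs catalyst, (H2IMes)(PCy3)Cl2Ru=CHPh (10 mol%), toluene (2 mM), 80 °C
Reagents that add atoms: none
Why: In this ring-closing metathesis the ruthenium alkylidene should load on the monosubstituted vinyl group and close onto the 1,1-disubstituted alkene, forming the trisubstituted C8=C9 bond of the seven-membered ring, whose (Z) geometry is enforced by ring size. The trans-disposed arms on C1 and C5 give the trans-fused hydroazulene, and no stereocentre is touched.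

Step 22
Reactants: 30 (3S,3aS,4R,8R,8aS)-3-hydroxy-6,8a-dimethyl-8-[(3-methylbutanoyl)oxy]-3-(propan-2-yl)-1,2,3,3a,4,5,8,8a-octahydroazulen-4-yl 4-[(tert-butyldimethylsilyl)oxy]benzoate
Product: 31 (3S,3aS,4R,8R,8aS)-3-hydroxy-6,8a-dimethyl-8-[(3-methylbutanoyl)oxy]-3-(propan-2-yl)-1,2,3,3a,4,5,8,8a-octahydroazulen-4-yl 4-hydroxybenzoate (CNP0086724.4)
Conditions: HF·pyridine, pyridine, THF, 0 °C
Reagents that add atoms: none
Why: The aryl silyl ether is by far the most fluoride-labile group. Buffered HF·pyridine should remove it without touching the two esters, the tertiary alcohol or the allylic system.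

## Compound list

1 | buta-1,3-diene | C=CC=C | starting material
2 | dimethyl mesaconate, dimethyl (2E)-2-methylbut-2-enedioate | COC(=O)/C=C(\C)C(=O)OC | starting material
3 | dimethyl (1S,2S)-1-methylcyclohex-4-ene-1,2-dicarboxylate | COC(=O)[C@@]1(C)CC=CC[C@@H]1C(=O)OC | intermediate
4 | (1S,6S)-6-(methoxycarbonyl)-6-methylcyclohex-3-ene-1-carboxylic acid | COC(=O)[C@@]1(C)CC=CC[C@@H]1C(=O)O | intermediate
5 | mixed anhydride of 4 with isobutyl hydrogen carbonate | COC(=O)[C@@]1(C)CC=CC[C@@H]1C(=O)OC(=O)OCC(C)C | intermediate (not isolated)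
6 | methyl (1S,6S)-6-(hydroxymethyl)-1-methylcyclohex-3-ene-1-carboxylate | COC(=O)[C@@]1(C)CC=CC[C@@H]1CO | intermediate
7 | methyl (1S,6S)-6-{[(tert-butyldimethylsilyl)oxy]methyl}-1-methylcyclohex-3-ene-1-carboxylate | COC(=O)[C@@]1(C)CC=CC[C@@H]1CO[Si](C)(C)C(C)(C)C | intermediate
8 | secondary ozonide (1,2,4-trioxolane across C3 and C11) of 7 | COC(=O)[C@@]1(C)CC2OOC(O2)C[C@@H]1CO[Si](C)(C)C(C)(C)C | intermediate (not isolated)
9 | methyl (2S,3S)-3-{[(tert-butyldimethylsilyl)oxy]methyl}-2-methyl-5-oxo-2-(2-oxoethyl)pentanoate | COC(=O)[C@@](C)(CC=O)[C@H](CC=O)CO[Si](C)(C)C(C)(C)C | intermediate (not isolated)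
10 | methyl (1S,5S)-5-{[(tert-butyldimethylsilyl)oxy]methyl}-4-formyl-1-methylcyclopent-3-ene-1-carboxylate | COC(=O)[C@@]1(C)CC=C(C=O)[C@@H]1CO[Si](C)(C)C(C)(C)C | intermediate
11 | methyl (1S,5S)-5-{[(tert-butyldimethylsilyl)oxy]methyl}-4-(1-hydroxyethyl)-1-methylcyclopent-3-ene-1-carboxylate (carbinol epimers) | COC(=O)[C@@]1(C)CC=C(C(C)O)[C@@H]1CO[Si](C)(C)C(C)(C)C | intermediate
12 | methyl (1S,5S)-4-acetyl-5-{[(tert-butyldimethylsilyl)oxy]methyl}-1-methylcyclopent-3-ene-1-carboxylate | COC(=O)[C@@]1(C)CC=C(C(C)=O)[C@@H]1CO[Si](C)(C)C(C)(C)C | intermediate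
13 | methyl (1S,2S,3R)-3-acetyl-2-{[(tert-butyldimethylsilyl)oxy]methyl}-3-hydroperoxy-1-methylcyclopentane-1-carboxylate | COC(=O)[C@@]1(C)CC[C@](OO)(C(C)=O)[C@@H]1CO[Si](C)(C)C(C)(C)C | intermediate (not isolated)
14 | methyl (1S,2S,3R)-3-acetyl-2-{[(tert-butyldimethylsilyl)oxy]methyl}-3-hydroxy-1-methylcyclopentane-1-carboxylate | COC(=O)[C@@]1(C)CC[C@](O)(C(C)=O)[C@@H]1CO[Si](C)(C)C(C)(C)C | intermediate
15 | methyl (1S,2S,3R)-2-{[(tert-butyldimethylsilyl)oxy]methyl}-3-hydroxy-1-methyl-3-(prop-1-en-2-yl)cyclopentane-1-carboxylate | COC(=O)[C@@]1(C)CC[C@](O)(C(C)=C)[C@@H]1CO[Si](C)(C)C(C)(C)C | intermediate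
16 | methyl (1S,2S,3S)-2-{[(tert-butyldimethylsilyl)oxy]methyl}-3-hydroxy-1-methyl-3-(propan-2-yl)cyclopentane-1-carboxylate | COC(=O)[C@@]1(C)CC[C@](O)(C(C)C)[C@@H]1CO[Si](C)(C)C(C)(C)C | intermediate
17 | (1S,2S,3S)-2-{[(tert-butyldimethylsilyl)oxy]methyl}-3-hydroxy-1-methyl-3-(propan-2-yl)cyclopentane-1-carbaldehyde | O=C[C@@]1(C)CC[C@](O)(C(C)C)[C@@H]1CO[Si](C)(C)C(C)(C)C | intermediate
18 | 1-[(1S,2S,3S)-2-{[(tert-butyldimethylsilyl)oxy]methyl}-3-hydroxy-1-methyl-3-(propan-2-yl)cyclopentyl]prop-2-en-1-ol (C10 epimers) | C=CC(O)[C@@]1(C)CC[C@](O)(C(C)C)[C@@H]1CO[Si](C)(C)C(C)(C)C | intermediate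
19 | 1-[(1S,2S,3S)-2-{[(tert-butyldimethylsilyl)oxy]methyl}-3-hydroxy-1-methyl-3-(propan-2-yl)cyclopentyl]prop-2-en-1-one | C=CC(=O)[C@@]1(C)CC[C@](O)(C(C)C)[C@@H]1CO[Si](C)(C)C(C)(C)C | intermediate
20 | (1R)-1-[(1S,2S,3S)-2-{[(tert-butyldimethylsilyl)oxy]methyl}-3-hydroxy-1-methyl-3-(propan-2-yl)cyclopentyl]prop-2-en-1-ol | C=C[C@@H](O)[C@@]1(C)CC[C@](O)(C(C)C)[C@@H]1CO[Si](C)(C)C(C)(C)C | intermediate
21 | (1R)-1-[(1S,2S,3S)-2-{[(tert-butyldimethylsilyl)oxy]methyl}-3-hydroxy-1-methyl-3-(propan-2-yl)cyclopentyl]prop-2-en-1-yl 3-methylbutanoate | C=C[C@@H](OC(=O)CC(C)C)[C@@]1(C)CC[C@](O)(C(C)C)[C@@H]1CO[Si](C)(C)C(C)(C)C | intermediate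
22 | (1R)-1-[(1S,2S,3S)-3-hydroxy-2-(hydroxymethyl)-1-methyl-3-(propan-2-yl)cyclopentyl]prop-2-en-1-yl 3-methylbutanoate | C=C[C@@H](OC(=O)CC(C)C)[C@@]1(C)CC[C@](O)(C(C)C)[C@@H]1CO | intermediate
23 | (1R)-1-[(1S,2R,3S)-2-formyl-3-hydroxy-1-methyl-3-(propan-2-yl)cyclopentyl]prop-2-en-1-yl 3-methylbutanoate | C=C[C@@H](OC(=O)CC(C)C)[C@@]1(C)CC[C@](O)(C(C)C)[C@@H]1C=O | intermediate
24 | (1R)-1-[(1S,2S,3S)-3-hydroxy-2-[(1R)-1-hydroxy-3-methylbut-3-en-1-yl]-1-methyl-3-(propan-2-yl)cyclopentyl]prop-2-en-1-yl 3-methylbutanoate | C=C[C@@H](OC(=O)CC(C)C)[C@@]1(C)CC[C@](O)(C(C)C)[C@@H]1[C@H](O)CC(C)=C | intermediate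
25 | 4-hydroxybenzoic acid | OC(=O)c1ccc(O)cc1 | starting material
26 | tert-butyldimethylsilyl 4-[(tert-butyldimethylsilyl)oxy]benzoate | CC(C)(C)[Si](C)(C)OC(=O)c1ccc(O[Si](C)(C)C(C)(C)C)cc1 | intermediate (not isolated)
27 | 4-[(tert-butyldimethylsilyl)oxy]benzoic acid | OC(=O)c1ccc(O[Si](C)(C)C(C)(C)C)cc1 | intermediate
28 | 4-[(tert-butyldimethylsilyl)oxy]benzoic 2,4,6-trichlorobenzoic anhydride | O=C(OC(=O)c1c(Cl)cc(Cl)cc1Cl)c1ccc(O[Si](C)(C)C(C)(C)C)cc1 | intermediate (not isolated)
29 | (1R)-1-[(1S,2S,5S)-2-hydroxy-5-methyl-5-{(1R)-1-[(3-methylbutanoyl)oxy]prop-2-en-1-yl}-2-(propan-2-yl)cyclopentyl]-3-methylbut-3-en-1-yl 4-[(tert-butyldimethylsilyl)oxy]benzoate | C=C[C@@H](OC(=O)CC(C)C)[C@@]1(C)CC[C@](O)(C(C)C)[C@@H]1[C@H](OC(=O)c2ccc(O[Si](C)(C)C(C)(C)C)cc2)CC(C)=C | intermediate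
30 | (3S,3aS,4R,8R,8aS)-3-hydroxy-6,8a-dimethyl-8-[(3-methylbutanoyl)oxy]-3-(propan-2-yl)-1,2,3,3a,4,5,8,8a-octahydroazulen-4-yl 4-[(tert-butyldimethylsilyl)oxy]benzoate | CC1=C[C@@H](OC(=O)CC(C)C)[C@@]2(C)CC[C@](O)(C(C)C)[C@@H]2[C@H](OC(=O)c2ccc(O[Si](C)(C)C(C)(C)C)cc2)C1 | intermediate
31 | (3S,3aS,4R,8R,8aS)-3-hydroxy-6,8a-dimethyl-8-[(3-methylbutanoyl)oxy]-3-(propan-2-yl)-1,2,3,3a,4,5,8,8a-octahydroazulen-4-yl 4-hydroxybenzoate | CC1=C[C@@H](OC(=O)CC(C)C)[C@@]2(C)CC[C@](O)(C(C)C)[C@@H]2[C@H](OC(=O)c2ccc(O)cc2)C1 | target

## Step count and least certain steps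

Total: 22 steps. Longest linear sequence: 21 steps (steps 1–18 and 20–22, from 1 and 2 to 31); step 19 is a one-step side branch from 25.

**Step 1 (key step).** Two processes may fail. The rate may be too low for a trisubstituted dienophile with butadiene. Enantioface selectivity may erode through competitive binding of the boron to the ester on the methyl-bearing carbon, which lacks the organising α-C–H contact. The fallback replaces catalyst control by a covalently bound auxiliary on the C6 carbonyl, and sets out from 2:
- 2 is half-saponified at the less hindered ester (KOH, 1 equiv, MeOH, 0 °C) to (2E)-4-methoxy-3-methyl-4-oxobut-2-enoic acid F1.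
- F1 is N-acylated onto (4S)-4-benzyl-1,3-oxazolidin-2-one (pivaloyl chloride, Et3N, LiCl, THF) to give the acyl imide F2.
- Et2AlCl-promoted cycloaddition of F2 with 1 (CH2Cl2, −78 to −30 °C) should proceed through the chelated s-cis imide, with one face covered by the benzyl group, and give the adduct imide F3.
- LiBH4 (THF, 1 equiv H2O, 0 °C) removes the auxiliary reductively, leaves the hindered methyl ester, and returns to the route at 6. Steps 2 and 3 are then unnecessary.

**Step 5.** The process at risk is the direction of the aldol closure. Enamine formation and attack from C2 instead of C4 would give the regioisomeric enal with the formyl group next to C1, because both aldehydes are CH2CHO units and differ only at the β-carbon. The fallback uses a thermodynamically controlled Dieckmann closure and sets out again from 7: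
- Ozonolysis in methanolic base (O3, NaOH, MeOH/CH2Cl2, −78 °C) turns the alkene directly into the triester F4.
- Dieckmann condensation under equilibrating conditions (NaOMe, MeOH/toluene) should give the β-keto ester F5. The alternative regioisomer would place the enolised keto ester next to quaternary C1 and is disfavoured at equilibrium.
- NaBH4 (MeOH, 0 °C) gives the hydroxy ester F6.
- Dehydration (Burgess reagent, toluene, 50 °C) gives the cyclopentene diester F7.
- iBu2AlH (CH2Cl2, −78 °C) reduces the unhindered conjugated ester to the allylic alcohol F8.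
- MnO2 returns to the route at 10.

**Step 9.** The free tertiary alkoxide next to the ketone may trigger α-ketol rearrangement (ring expansion) or transesterification onto the cis C10 ester, and enolisation of the methyl ketone may stall the olefination. The fallback masks the carbinol, and sets out from 14:
- Silylation (Me3SiOTf, 2,6-lutidine, CH2Cl2, −78 °C) gives the trimethylsilyl ether F9, which can no longer form an alkoxide.
- Methylenation (Ph3P=CH2, THF) gives the silylated isopropenyl compound F10.
- K2CO3/MeOH removes the tertiary trimethylsilyl group in the presence of the primary tert-butyldimethylsilyl ether and returns to the route at 15.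

**Step 18.** Conversion may be slow because the aldehyde is flanked by two fully substituted carbons and the borane is bulky, and facial selectivity may be poor if the substrate bias opposes the reagent. The fallback replaces asymmetric C–C bond formation by asymmetric hydride delivery to a ketone whose two flanks differ strongly in size, and sets out from 23:
- Unselective Barbier addition (2-methylallyl bromide, Zn, THF/aq. NH4Cl) gives the C6-epimeric alcohols F11.
- Dess–Martin oxidation gives the β,γ-unsaturated ketone F12.
- CBS reduction ((S)-2-methyl-CBS-oxazaborolidine, catecholborane, toluene, −78 °C), with ring carbon C5 as the large and the methallyl CH2 as the small group, should give 24.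

**Step 21.** Turnover may be slow, with competing dimerisation, because the vinyl group sits next to a quaternary carbon and an acyloxy group, and the 1,1-disubstituted alkene is screened by the aroyloxy group. The fallback changes the order of ring closure and acylation, and sets out from 24:
- Metathesis on the free homoallylic alcohol (same ruthenium catalyst, toluene, 80 °C) should give the bicyclic hydroxy ester F13.
- Yamaguchi esterification of F13 with 27 returns to the route at 30.

## Further compounds

F1 | step 1 | (2E)-4-methoxy-3-methyl-4-oxobut-2-enoic acid | COC(=O)/C(C)=C/C(=O)O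
F2 | step 1 | (4S)-4-benzyl-3-[(2E)-4-methoxy-3-methyl-4-oxobut-2-enoyl]-1,3-oxazolidin-2-one | COC(=O)/C(C)=C/C(=O)N1[C@@H](Cc2ccccc2)COC1=O
F3 | step 1 | methyl (1S,6S)-6-{[(4S)-4-benzyl-2-oxo-1,3-oxazolidin-3-yl]carbonyl}-1-methylcyclohex-3-ene-1-carboxylate | COC(=O)[C@@]1(C)CC=CC[C@@H]1C(=O)N2[C@@H](Cc3ccccc3)COC2=O
F4 | step 5 | dimethyl (3S,4S)-4-{[(tert-butyldimethylsilyl)oxy]methyl}-3-(methoxycarbonyl)-3-methylhexanedioate | COC(=O)[C@@](C)(CC(=O)OC)[C@H](CC(=O)OC)CO[Si](C)(C)C(C)(C)C
F5 | step 5 | dimethyl (1S,2S)-2-{[(tert-butyldimethylsilyl)oxy]methyl}-1-methyl-4-oxocyclopentane-1,3-dicarboxylate (C3 epimers) | COC(=O)[C@@]1(C)CC(=O)C(C(=O)OC)[C@@H]1CO[Si](C)(C)C(C)(C)C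
F6 | step 5 | dimethyl (1S,2S)-2-{[(tert-butyldimethylsilyl)oxy]methyl}-4-hydroxy-1-methylcyclopentane-1,3-dicarboxylate (C3 and C4 epimers) | COC(=O)[C@@]1(C)CC(O)C(C(=O)OC)[C@@H]1CO[Si](C)(C)C(C)(C)C
F7 | step 5 | dimethyl (4S,5R)-5-{[(tert-butyldimethylsilyl)oxy]methyl}-4-methylcyclopent-1-ene-1,4-dicarboxylate | COC(=O)[C@@]1(C)CC=C(C(=O)OC)[C@@H]1CO[Si](C)(C)C(C)(C)C
F8 | step 5 | methyl (1S,5S)-5-{[(tert-butyldimethylsilyl)oxy]methyl}-4-(hydroxymethyl)-1-methylcyclopent-3-ene-1-carboxylate | COC(=O)[C@@]1(C)CC=C(CO)[C@@H]1CO[Si](C)(C)C(C)(C)C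
F9 | step 9 | methyl (1S,2S,3R)-3-acetyl-2-{[(tert-butyldimethylsilyl)oxy]methyl}-1-methyl-3-[(trimethylsilyl)oxy]cyclopentane-1-carboxylate | COC(=O)[C@@]1(C)CC[C@](O[Si](C)(C)C)(C(C)=O)[C@@H]1CO[Si](C)(C)C(C)(C)C
F10 | step 9 | methyl (1S,2S,3R)-2-{[(tert-butyldimethylsilyl)oxy]methyl}-1-methyl-3-(prop-1-en-2-yl)-3-[(trimethylsilyl)oxy]cyclopentane-1-carboxylate | COC(=O)[C@@]1(C)CC[C@](O[Si](C)(C)C)(C(C)=C)[C@@H]1CO[Si](C)(C)C(C)(C)C
F11 | step 18 | (1R)-1-[(1S,2S,3S)-3-hydroxy-2-(1-hydroxy-3-methylbut-3-en-1-yl)-1-methyl-3-(propan-2-yl)cyclopentyl]prop-2-en-1-yl 3-methylbutanoate (C6 epimers) | C=C[C@@H](OC(=O)CC(C)C)[C@@]1(C)CC[C@](O)(C(C)C)[C@@H]1C(O)CC(C)=C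
F12 | step 18 | (1R)-1-[(1S,2R,3S)-3-hydroxy-1-methyl-2-(3-methylbut-3-enoyl)-3-(propan-2-yl)cyclopentyl]prop-2-en-1-yl 3-methylbutanoate | C=C[C@@H](OC(=O)CC(C)C)[C@@]1(C)CC[C@](O)(C(C)C)[C@@H]1C(=O)CC(C)=C
F13 | step 21 | (3S,3aS,4R,8R,8aS)-3,4-dihydroxy-6,8a-dimethyl-3-(propan-2-yl)-1,2,3,3a,4,5,8,8a-octahydroazulen-8-yl 3-methylbutanoate | CC1=C[C@@H](OC(=O)CC(C)C)[C@@]2(C)CC[C@](O)(C(C)C)[C@@H]2[C@H](O)C1
A1 | alternative 1 | 2-[(Z)-1-hydroxy-3-methyl-4-(trimethylsilyl)but-3-en-1-yl]-3-methyl-3-[1-(trimethylsilyl)ethenyl]cyclopentan-1-one (C1 and C5 as in 31, C6 epimeric) | C=C([Si](C)(C)C)[C@@]1(C)CCC(=O)[C@@H]1[C@@H](O)C/C(C)=C\[Si](C)(C)C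
A2 | alternative 1 | 3-methylcyclopent-2-en-1-one | CC1=CC(=O)CC1
A3 | alternative 1 | (3Z)-3-methyl-4-(trimethylsilyl)but-3-enal | O=CC/C(C)=C\[Si](C)(C)C
A4 | alternative 1 | dimethyl[1-(trimethylsilyl)ethenyl]aluminium | C=C([Si](C)(C)C)[Al](C)C
A5 | alternative 2 | 6,10-dimethoxy-1,8-dimethyl-4-(propan-2-yl)-4-[(triethylsilyl)oxy]bicyclo[5.3.0]deca-5,7,9-trien-2-one (daucane numbering) | CC=1C=C(OC)[C@@]2(C)C(=O)C[C@](O[Si](CC)(CC)CC)(C(C)C)C2=C(OC)C1
A6 | alternative 2 | 2-diazo-5-(2,6-dimethoxy-4-methylphenyl)-6-methyl-5-[(triethylsilyl)oxy]heptan-3-one | CC(=[N+]=[N-])C(=O)C[C@](O[Si](CC)(CC)CC)(C(C)C)c1c(OC)cc(C)cc1OC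
A7 | alternative 3 | C10 enone of the complete daucane skeleton with the 4-[(tert-butyldimethylsilyl)oxy]benzoate at C6 | CC1=CC(=O)[C@@]2(C)CC[C@](O)(C(C)C)[C@@H]2[C@H](OC(=O)c2ccc(O[Si](C)(C)C(C)(C)C)cc2)C1
A8 | alternative 3 | trimethylsilyl enol ether (C8=C10) of the corresponding trans-hydrindan-10-one | CC1=C(O[Si](C)(C)C)[C@@]2(C)CC[C@](O)(C(C)C)[C@@H]2[C@H](OC(=O)c2ccc(O[Si](C)(C)C(C)(C)C)cc2)C1
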